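Atom numbering used throughout (daucane): C1 = quaternary ring-fusion carbon (CH3), C2 (OAc), C3 (CH2), C4 (OH, isopropyl) and C5 (ring-fusion CH) form the five-membered ring; C1, C10 (OAc), C9, C8 (CH3; C8–C9 oxirane), C7 (CH2), C6 (O-angelate) and C5 form the seven-membered ring. β = the face of the C1 methyl group, α = the other face. Compound numbers are bold in the prose; atoms always carry a "C" or "O".

## Analysis of the target

The target **24** is a trans-fused bicyclo[5.3.0]decane (daucane) with eight stereocentres: 1R, 2S, 4R, 5S, 6S, 8R, 9S, 10S. On the β face lie the C1 methyl, the C4 hydroxyl and the C8 methyl; on the α face lie H5, the oxygens at C2, C6 and C10, the oxirane oxygen and the isopropyl group. Oxygen sits on every second carbon of the ten-carbon perimeter (C2, C4, C6, C8, C10), so the quaternary C1 is flanked by two secondary carbinols (C2, C10) and C5 by two more (C4, C6). The feature that decides the strategy is the fragment C5–C6(O)–C7–C8(CH3)–C9–C10(O) of the seven-membered ring: atom for atom it is the ring of 3,5-dimethoxytoluene, and only the seventh ring atom, C1, is missing. The sensitive groups are the angelate (a (Z)-enoate that isomerises to the tiglate with base or nucleophiles), the trisubstituted oxirane next to an acyloxy group, and the tertiary C4 hydroxyl, which is β to both C2 and C6 and therefore prone to retro-aldol cleavage or dehydration whenever those carbons are carbonyls. The hard points are the seven-membered ring with the quaternary centre, the trans fusion, three carbinols (C2, C6, C10) whose hydrogens must all be delivered on the face of the angular methyl, and four hydroxyls that end in three different states (two acetates, one angelate, one free).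

## Retrosynthetic reasoning

**Ester and oxirane (24 ⇒ 23 ⇒ 22).** The two acetates are cut first because O2 and O10 are both secondary and O4 is tertiary, so one acylation of **23** finishes the synthesis. The oxirane is cut next: its oxygen is cis to O10, so a hydroxyl-directed epoxidation of the allylic alcohol **22** sets C8 and C9 together from C10.

**C10 carbinol and angelate (22 ⇒ 20 ⇒ 17 + 18).** C10–H is cut back to the enone **20**. O2 and O10 are 1,3-syn across C1, so a chelation-controlled reduction from the free C2 hydroxyl sets C10. The angelate is attached before that, at the stage of **17**, where O6 is the only secondary hydroxyl that is not neopentylic; the acid is **18**.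

**C2 and C6 carbinols (17 ⇒ 15).** Both C2 and C6 are β to the tertiary C4 hydroxyl and both need hydride from the β face, the face on which O4 lies. They are therefore cut back together to the dione **15** and set by hydroxyl-directed intramolecular hydride delivery. C10 must not be a carbonyl at this point, because the new C2 hydroxyl would direct hydride to the wrong face of C10; in **15** it is still masked as an enol ether.

**Enol ether (15 ⇒ 14).** **15** is the mono-hydrolysis product of the bis(enol ether) **14**. The forward step has to protonate C5, add the new oxygen at C6 and leave the second enol ether as a vinylogous ester.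

**Key disconnection (14 ⇒ 12).** In **14** the bonds C1–C5 and C1–C10 are cut and C5–C10 is re-formed, which restores an aromatic ring. The precursor is the acyclic diazoketone **12**, with one stereocentre (C4) and the carbene carbon (C1) already carrying the methyl group. The forward reaction is an intramolecular Büchner ring expansion: it closes the five-membered ring, inserts C1 into the arene to make the seven-membered ring, creates the quaternary centre and delivers O6, O10 and the C8 methyl from the arene. The carbene carbon is chosen as C1 and not C5 because the angular methyl then arrives with the carbene, and because the benzylic carbon is then C4, whose oxygen is needed later as the directing group.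

**Diazoketone (12 ⇒ 10 ⇒ 9 ⇒ 8 ⇒ 7).** The diazo group comes from the ethyl ketone **10** by regioselective diazo transfer. **10** is the silyl ether of the tertiary aldol **9**; the silyl group is needed only to keep the hydroxyl out of the carbenoid step. A direct aldol onto a 2,6-disubstituted aryl isopropyl ketone is not credible, so **9** is reached by oxidation of the 1,3-diol **8**, which comes from reductive opening of the epoxy alcohol **7**.

**C4–aryl bond (7 ⇒ 4 + 5).** The tertiary carbinol is cut at the C4–aryl bond. The aryl anion **6**, made from **5** by lithiation between the methoxy groups, adds to the epoxy ketone **4**. The oxirane has two jobs: it controls the face of the addition and so sets C4, and its oxygen becomes the C2 oxygen after the opening.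

**Epoxy ketone (4 ⇒ 3 ⇒ 1 + 2).** **4** is the catalytic asymmetric epoxidation product of the (E)-enone **3**, itself the olefination product of **1** and **2**. This is the only step in which absolute configuration enters; the other seven stereocentres are relayed from it.

## Alternatives that were turned down

Alternative 1: Ring-closing metathesis across C8=C9 (the textbook cut). The forward key step would close the cycloheptene from the cyclopentane diene A1, which carries a 1-hydroxyallyl arm on C1 and a 1-hydroxy-3-methylbut-3-enyl arm on C5. A1 must already contain six of the eight stereocentres: the quaternary C1 with both flanking carbinols, and two side-chain carbinols (C6, C10) that would have to be set by additions to exocyclic aldehydes without ring control. The key step forms one C=C bond and no stereocentre, and it has to form a trisubstituted olefin next to a neopentylic carbinol. The count would exceed twenty steps.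

Alternative 2: Chiral pool. (S)-Terpinen-4-ol A2 maps onto the five-membered ring: ozonolysis and intramolecular aldol condensation would give the cyclopentenecarbaldehyde A3, in which the C4 carbinol with its isopropyl group, the C1 methyl, C5 and C6 are bought. The key step would then be a conjugate addition of a C10 unit to C1 of A3, followed by closure of the seven-membered ring. It was turned down because C2 arrives as an unactivated CH2 and needs a late allylic oxidation; because the conjugate addition must create the quaternary centre at a β,β-disubstituted enal under the weak control of a remote tertiary alkoxide; and because the seven-membered ring, C6, C10 and the oxirane would still have to be built stepwise.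

Alternative 3: Seven-membered ring first. A catalytic asymmetric allylic alkylation of a cycloheptane-1,3-dione vinylogous ester would set C1 in A4, and the five-membered ring would be closed later from the allyl group. This suits daucanes at a low oxidation level. Here the allyl carbons would become C2–C3–C4 with C2 as a CH2 next to the quaternary centre, C5 and C6 would arrive as ring CH2 groups, and the vinylogous ester carbon (C8) would have to be changed from oxygen to methyl. Three C–H oxidations plus that exchange cost more than the stereocentre wins.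

Key step: step 8

Remarks on the chemistry (assumptions):
- The ester in the target SMILES is the (Z)-2-methylbut-2-enoate (angelate); **1** is taken as a catalogue β-ketophosphonate.
- Transient catalyst-bound or reagent-bound species (the rhodium carbenoid, boron-bound hydride donors) are described in the Why lines and not numbered; every intermediate that accumulates in the flask is numbered.

## Route

Step 1
Reactants: 1 dimethyl (3-methyl-2-oxobutyl)phosphonate; 2 propanal
Product: 3 (E)-2-methylhept-4-en-3-one
Conditions: Ba(OH)2, THF/H2O (40:1), rt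
Reagents that add atoms: none
Why: Horner–Wadsworth–Emmons olefination; the stabilised β-ketophosphonate anion and an unbranched aldehyde should give the (E)-enone, and the mild barium hydroxide conditions avoid self-condensation of 2.

Step 2
Reactants: 3 (E)-2-methylhept-4-en-3-one
Product: 4 (4R,5S)-4,5-epoxy-2-methylheptan-3-one
Conditions: La(O-iPr)3 (5 mol%), (S)-BINOL (5 mol%), Ph3As=O (5 mol%), TBHP, 4 Å MS, THF, rt
Reagents that add atoms: tert-butyl hydroperoxide, CC(C)(C)OO
Why: Catalytic asymmetric nucleophilic (Weitz–Scheffer type) epoxidation of an (E)-enone with a lanthanum–BINOL peroxide; the (S)-ligand is the antipode expected to give the (αR,βS)-oxirane, the E geometry fixes the trans relationship, and this is the only step that introduces absolute configuration.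

Step 3
Reactants: 4 (4R,5S)-4,5-epoxy-2-methylheptan-3-one; 5 3,5-dimethoxytoluene
Product: 7 (1R)-1-(2,6-dimethoxy-4-methylphenyl)-1-[(2R,3S)-3-ethyloxiran-2-yl]-2-methylpropan-1-ol, via aryllithium 6 (not isolated)
Conditions: 5, n-BuLi, THF, 0 °C to rt; then 4, −78 °C; AcOH, −78 °C
Reagents that add atoms: none
Why: Directed ortho-lithiation at the position flanked by both methoxy groups gives 6, which adds to the ketone faster than to the oxirane. In the lithium-chelate (Cram) arrangement the oxirane C–C bond lies on one face of the carbonyl group, so the aryl group should enter from the other face and set C4 as R.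

Step 4
Reactants: 7 (1R)-1-(2,6-dimethoxy-4-methylphenyl)-1-[(2R,3S)-3-ethyloxiran-2-yl]-2-methylpropan-1-ol
Product: 8 (3S,5R)-5-(2,6-dimethoxy-4-methylphenyl)-6-methylheptane-3,5-diol
Conditions: Red-Al, THF, 0 °C to rt; aq. Rochelle salt
Reagents that add atoms: none
Why: Red-Al opening of a 2,3-epoxy alcohol: the aluminate bound to the tertiary alkoxide delivers hydride to the proximal oxirane carbon (C3), which should give the 1,3-diol and leave C4 untouched.

Step 5
Reactants: 8 (3S,5R)-5-(2,6-dimethoxy-4-methylphenyl)-6-methylheptane-3,5-diol
Product: 9 (5R)-5-(2,6-dimethoxy-4-methylphenyl)-5-hydroxy-6-methylheptan-3-one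
Conditions: Dess–Martin periodinane, pyridine, CH2Cl2, 0 °C to rt
Reagents that add atoms: none
Why: Dess–Martin oxidation of the only oxidisable (secondary) hydroxyl; the carbinol centre inherited from the oxirane is erased and C4 remains the only stereocentre.

Step 6
Reactants: 9 (5R)-5-(2,6-dimethoxy-4-methylphenyl)-5-hydroxy-6-methylheptan-3-one
Product: 10 (5R)-5-(2,6-dimethoxy-4-methylphenyl)-6-methyl-5-(trimethylsilyloxy)heptan-3-one
Conditions: TMS-imidazole, CH2Cl2, rt
Reagents that add atoms: 1-(trimethylsilyl)imidazole, C[Si](C)(C)n1ccnc1
Why: Silylation of a hindered tertiary alcohol with a neutral silyl-transfer reagent that does not enolise the ketone; the hydroxyl must be capped because a free O–H five atoms from the carbene carbon would give O–H insertion in step 8.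

Step 7
Reactants: 10 (5R)-5-(2,6-dimethoxy-4-methylphenyl)-6-methyl-5-(trimethylsilyloxy)heptan-3-one
Product: 12 (5R)-2-diazo-5-(2,6-dimethoxy-4-methylphenyl)-6-methyl-5-(trimethylsilyloxy)heptan-3-one, via trifluoroacetyl ketone 11 (not isolated)
Conditions: LiHMDS, THF, −78 °C; CF3CO2CH2CF3; then MsN3, Et3N, H2O, MeCN, rt
Reagents that add atoms: methanesulfonyl azide, CS(=O)(=O)N=[N+]=[N-]
Why: Detrifluoroacetylative (Danheiser) diazo transfer: the kinetic lithium enolate forms on the ethyl side because the other α-carbon (C3) is neopentylic, so the activating trifluoroacetyl group and then the diazo group should enter at C1 only.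

Step 8
Reactants: 12 (5R)-2-diazo-5-(2,6-dimethoxy-4-methylphenyl)-6-methyl-5-(trimethylsilyloxy)heptan-3-one
Product: 14 (1S,4R)-6,10-dimethoxy-4-(trimethylsilyloxy)dauca-5,7,9-trien-2-one (1β-CH3 and 4β-OSiMe3), via norcaradiene 13 (not isolated)
Conditions: Rh2(OAc)4 (1 mol%), CH2Cl2, rt, slow addition of 12
Reagents that add atoms: none
Why: Intramolecular Büchner reaction (arene cyclopropanation, then 6π electrocyclic opening of the norcaradiene), the known route from 1-diazo-4-arylbutan-2-ones and their 1-methyl homologues to hydroazulenones. Loss of N2 gives an electrophilic rhodium carbenoid at C1 that adds across the ipso–ortho bond C5–C10 of the very electron-rich arene; this closes the five-membered ring C1–C2–C3–C4–C5 by exo attack on the ipso carbon through a five-membered transition state and gives the cyclopropane of 13. Disrotatory opening of 13 breaks the former aromatic bond C5–C10, so C1 is inserted into the ring and the seven-membered ring C1–C10–C9–C8–C7–C6–C5 is closed by ring expansion, with O6, O10 and the C8 methyl delivered by the arene as two enol ethers and a trisubstituted olefin. C1 is the only new stereocentre and is quaternary because the carbene carbon carries the methyl group, so 14 cannot tautomerise by 1,5-hydrogen shift. Its configuration is relayed from C4: between two ortho-methoxy groups, A(1,3) strain places the small C4–O bond near the ring plane (eclipsing the distal methoxy group) and the isopropyl group under the ring, so the tether carrying the carbenoid reaches the face anti to isopropyl and the methyl group ends cis to the C4 oxygen. The step needs chemoselectivity for the arene over a 1,2-hydride shift from the methyl group and over 1,5-insertion into the isopropyl C–H; the double methoxy activation of the ipso carbon, the blocked ortho positions (no aromatic substitution to a tetralone) and the low stationary carbenoid concentration are what should secure it.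

Step 9
Reactants: 14 (1S,4R)-6,10-dimethoxy-4-(trimethylsilyloxy)dauca-5,7,9-trien-2-one
Product: 15 (1S,4R,5R)-4-hydroxy-10-methoxydauca-7,9-diene-2,6-dione (trans-fused; 5α-H and 4β-OH)
Conditions: PPTS (cat.), acetone/H2O (10:1), rt
Reagents that add atoms: water, O
Why: Acid hydrolysis of an enol ether: C5 of the trienyl bis-ether is protonated to a pentadienyl cation stabilised by both methoxy groups, water adds at its less hindered terminus C6 (C10 is neopentylic), and the remaining methoxy-dienone is a vinylogous ester that resists further hydrolysis, while the tertiary silyl ether is cleaved. C5 is α to the new carbonyl and should settle under these equilibrating conditions in the trans-fused form (5α-H), in which C6 avoids the α-isopropyl group and its carbonyl is hydrogen-bonded to the 4β-hydroxyl.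

Step 10
Reactants: 15 (1S,4R,5R)-4-hydroxy-10-methoxydauca-7,9-diene-2,6-dione
Product: 17 (1R,2S,4R,5S,6S)-2,4,6-trihydroxydauc-8-en-10-one (2α,4β,6α-triol), via triol dienol ether 16 (not isolated)
Conditions: Me4NBH(OAc)3, MeCN/AcOH (1:1), −30 to 0 °C; aq. Rochelle salt; then (CO2H)2 (cat.), THF/H2O, 0 °C to rt
Reagents that add atoms: water, O
Why: Evans–Saksena hydroxyl-directed reduction: the C4 hydroxyl exchanges onto boron and hydride is delivered intramolecularly from the β face to the two carbonyls that are β to it, C2 (across the cyclopentane) and C6 (chair transition state), which should give the 2α- and 6α-alcohols (1,3-anti to O4); C10 cannot be reduced because it is still an enol ether. Dilute acid then protonates C7 of the dienol ether and water adds at C10, which unveils the C8=C9 enone.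

Step 11
Reactants: 17 (1R,2S,4R,5S,6S)-2,4,6-trihydroxydauc-8-en-10-one; 18 angelic acid ((Z)-2-methylbut-2-enoic acid)
Product: 20 (1R,2S,4R,5S,6S)-2,4-dihydroxy-10-oxodauc-8-en-6-yl (2Z)-2-methylbut-2-enoate (6α-angelate), via mixed anhydride 19 (not isolated)
Conditions: 18, 2,4,6-Cl3C6H2COCl, Et3N, toluene, rt; then 17, 60 °C
Reagents that add atoms: none
Why: Yamaguchi esterification through 19; C6–OH is the only secondary hydroxyl not attached to the quaternary C1 (C2–OH is neopentylic, C4–OH tertiary), so the bulky mixed anhydride should acylate O6, and leaving out DMAP guards the (Z)-geometry of the angelate.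

Step 12
Reactants: 20 (1R,2S,4R,5S,6S)-2,4-dihydroxy-10-oxodauc-8-en-6-yl (2Z)-2-methylbut-2-enoate
Product: 22 (1R,2S,4R,5S,6S,10R)-2,4,10-trihydroxydauc-8-en-6-yl (2Z)-2-methylbut-2-enoate (2α,4β,10α-triol), via boron chelate 21 (not isolated)
Conditions: Et2BOMe, THF/MeOH (4:1), −78 °C; NaBH4; MeOH co-evaporation
Reagents that add atoms: none
Why: Narasaka–Prasad reduction: boron ties O2 and the C10 carbonyl into the six-membered chelate 21 and external hydride adds axially (1,2-addition), which should give the 2,10-syn diol, i.e. the 10α-alcohol; this is also the Felkin sense (hydride anti to the C1–C2 bond), and the ester survives borohydride at −78 °C.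

Step 13
Reactants: 22 (1R,2S,4R,5S,6S,10R)-2,4,10-trihydroxydauc-8-en-6-yl (2Z)-2-methylbut-2-enoate
Product: 23 (1R,2S,4R,5S,6S,8R,9S,10S)-8,9-epoxy-2,4,10-trihydroxydaucan-6-yl (2Z)-2-methylbut-2-enoate (8α,9α-oxirane)
Conditions: VO(acac)2 (5 mol%), TBHP, CH2Cl2, 0 °C to rt
Reagents that add atoms: tert-butyl hydroperoxide, CC(C)(C)OO
Why: Vanadium-catalysed hydroxyl-directed epoxidation of a cyclohept-2-enol: oxygen is delivered cis to the allylic C10 hydroxyl, i.e. to the α face, which sets C8 and C9 together; the electron-poor angelate double bond has no allylic hydroxyl and should not react.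

Step 14
Reactants: 23 (1R,2S,4R,5S,6S,8R,9S,10S)-8,9-epoxy-2,4,10-trihydroxydaucan-6-yl (2Z)-2-methylbut-2-enoate
Product: 24 (1R,2S,4R,5S,6S,8R,9S,10S)-2,10-diacetoxy-8,9-epoxy-4-hydroxydaucan-6-yl (2Z)-2-methylbut-2-enoate (target)
Conditions: Ac2O, pyridine, DMAP (cat.), CH2Cl2, 0 °C to rt
Reagents that add atoms: acetic anhydride, CC(=O)OC(C)=O
Why: DMAP-catalysed acetylation of the two secondary hydroxyls; the hindered tertiary C4 hydroxyl is not acylated under these conditions, and no stereocentre is touched.

## Compound list

1 | dimethyl (3-methyl-2-oxobutyl)phosphonate | CC(C)C(=O)CP(=O)(OC)OC | starting material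
2 | propanal | CCC=O | starting material
3 | (E)-2-methylhept-4-en-3-one | CC/C=C/C(=O)C(C)C | intermediate
4 | (4R,5S)-4,5-epoxy-2-methylheptan-3-one (trans-oxirane) | CC[C@@H]1O[C@H]1C(=O)C(C)C | intermediate
5 | 3,5-dimethoxytoluene | Cc1cc(OC)cc(OC)c1 | starting material
6 | (2,6-dimethoxy-4-methylphenyl)lithium | [Li]c1c(OC)cc(C)cc1OC | intermediate (not isolated)
7 | (1R)-1-(2,6-dimethoxy-4-methylphenyl)-1-[(2R,3S)-3-ethyloxiran-2-yl]-2-methylpropan-1-ol | CC[C@@H]1O[C@H]1[C@@](O)(C(C)C)c1c(OC)cc(C)cc1OC | intermediate
8 | (3S,5R)-5-(2,6-dimethoxy-4-methylphenyl)-6-methylheptane-3,5-diol | CC[C@H](O)C[C@@](O)(C(C)C)c1c(OC)cc(C)cc1OC | intermediate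
9 | (5R)-5-(2,6-dimethoxy-4-methylphenyl)-5-hydroxy-6-methylheptan-3-one | CCC(=O)C[C@@](O)(C(C)C)c1c(OC)cc(C)cc1OC | intermediate
10 | (5R)-5-(2,6-dimethoxy-4-methylphenyl)-6-methyl-5-(trimethylsilyloxy)heptan-3-one | CCC(=O)C[C@@](O[Si](C)(C)C)(C(C)C)c1c(OC)cc(C)cc1OC | intermediate
11 | (5R)-5-(2,6-dimethoxy-4-methylphenyl)-6-methyl-2-(trifluoroacetyl)-5-(trimethylsilyloxy)heptan-3-one (C2 epimers, enolised) | CC(C(=O)C(F)(F)F)C(=O)C[C@@](O[Si](C)(C)C)(C(C)C)c1c(OC)cc(C)cc1OC | intermediate (not isolated)
12 | (5R)-2-diazo-5-(2,6-dimethoxy-4-methylphenyl)-6-methyl-5-(trimethylsilyloxy)heptan-3-one | CC(=[N+]=[N-])C(=O)C[C@@](O[Si](C)(C)C)(C(C)C)c1c(OC)cc(C)cc1OC | intermediate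
13 | norcaradiene valence isomer of 14 (cyclopropane C1–C5–C10; double bonds C6=C7 and C8=C9) | COC1=CC(C)=C[C@]2(OC)[C@@]3(C)C(=O)C[C@@](O[Si](C)(C)C)(C(C)C)[C@@]123 | intermediate (not isolated)
14 | (1S,4R)-6,10-dimethoxy-4-(trimethylsilyloxy)dauca-5,7,9-trien-2-one (1β-CH3, 4β-OSiMe3) | COC1=CC(C)=CC(OC)=C2[C@]1(C)C(=O)C[C@@]2(O[Si](C)(C)C)C(C)C | intermediate
15 | (1S,4R,5R)-4-hydroxy-10-methoxydauca-7,9-diene-2,6-dione (4β-OH, 5α-H) | O=C1C=C(C)C=C(OC)[C@@]2(C)C(=O)C[C@@](O)(C(C)C)[C@H]12 | intermediate
16 | (1R,2S,4R,5S,6S)-10-methoxydauca-7,9-diene-2,4,6-triol (2α,4β,6α) | O[C@H]1C=C(C)C=C(OC)[C@@]2(C)[C@@H](O)C[C@@](O)(C(C)C)[C@H]12 | intermediate (not isolated)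
17 | (1R,2S,4R,5S,6S)-2,4,6-trihydroxydauc-8-en-10-one (2α,4β,6α) | O[C@H]1CC(C)=CC(=O)[C@@]2(C)[C@@H](O)C[C@@](O)(C(C)C)[C@H]12 | intermediate
18 | angelic acid ((Z)-2-methylbut-2-enoic acid) | C/C=C(/C)C(=O)O | starting material
19 | angelic 2,4,6-trichlorobenzoic anhydride | C/C=C(/C)C(=O)OC(=O)c1c(Cl)cc(Cl)cc1Cl | intermediate (not isolated)
20 | (1R,2S,4R,5S,6S)-2,4-dihydroxy-10-oxodauc-8-en-6-yl (2Z)-2-methylbut-2-enoate (6α-angelate) | C/C=C(/C)C(=O)O[C@H]1CC(C)=CC(=O)[C@@]2(C)[C@@H](O)C[C@@](O)(C(C)C)[C@H]12 | intermediate
21 | O2-diethylboryl chelate of 20 | C/C=C(/C)C(=O)O[C@H]1CC(C)=CC(=O)[C@@]2(C)[C@@H](OB(CC)CC)C[C@@](O)(C(C)C)[C@H]12 | intermediate (not isolated)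
22 | (1R,2S,4R,5S,6S,10R)-2,4,10-trihydroxydauc-8-en-6-yl (2Z)-2-methylbut-2-enoate (2α,4β,10α) | C/C=C(/C)C(=O)O[C@H]1CC(C)=C[C@@H](O)[C@@]2(C)[C@@H](O)C[C@@](O)(C(C)C)[C@H]12 | intermediate
23 | (1R,2S,4R,5S,6S,8R,9S,10S)-8,9-epoxy-2,4,10-trihydroxydaucan-6-yl (2Z)-2-methylbut-2-enoate (8α,9α-oxirane) | C/C=C(/C)C(=O)O[C@H]1C[C@@]2(C)O[C@H]2[C@@H](O)[C@@]2(C)[C@@H](O)C[C@@](O)(C(C)C)[C@H]12 | intermediate
24 | (1R,2S,4R,5S,6S,8R,9S,10S)-2,10-diacetoxy-8,9-epoxy-4-hydroxydaucan-6-yl (2Z)-2-methylbut-2-enoate (CNP0170993.1) | C/C=C(/C)C(=O)O[C@H]1C[C@@]2(C)O[C@H]2[C@@H](OC(C)=O)[C@@]2(C)[C@@H](OC(C)=O)C[C@@](O)(C(C)C)[C@H]12 | target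

## Step count and least certain steps

Total step count: 14. Longest linear sequence: 14 steps (from **1** and **2** to **24**); **5** and **18** enter as bought.

**Step 8 (key step).** The carbenoid may be diverted before it reaches the arene, by a 1,2-hydride shift from its own methyl group or by 1,5-insertion into the isopropyl C–H. The facial selectivity may also be incomplete, because it rests on the rotamer preference about the C4–aryl bond. The fallback moves the methyl group out of the carbenoid. It sets out from **1**: olefination with acetaldehyde in place of **2** gives (E)-2-methylhex-4-en-3-one F1. The operations of steps 2–7 then lead through the epoxy ketone F2, the epoxy alcohol F3, the diol F4, the hydroxy methyl ketone F5, its silyl ether F6 and the trifluoroacetyl diketone F7 to the terminal diazoketone F8. F8 is the classical substrate type for the Büchner reaction and has no β-hydrogen on the carbene carbon. Rh2(OAc)4 should give the 1-H cycloheptatriene F9. Its C1–H is the most acidic proton (α to the C2 carbonyl and doubly allylic); deprotonation (KHMDS, THF, −78 °C) and C-methylation with MeI on the face anti to the C4 isopropyl group comes back to the route at **14**.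

**Step 9.** Regiocontrol in the hydration of the pentadienyl cation may be lost (water at C10 gives the transposed vinylogous ester). The allylic tertiary C4–O bond may ionise, and C5 may not equilibrate fully. The fallback gives up the selective hydrolysis: from **14**, 1 M HCl in THF hydrolyses both enol ethers to the ene-trione (1R,4R,5R)-4-hydroxydauc-8-ene-2,6,10-trione F10. The directed reduction of step 10 is then run at −40 °C with limited reagent. C2 and C6, both β to the C4 hydroxyl, should react before C10, which is a hindered enone carbonyl that can only be reached from the newly formed C2 hydroxyl. This comes back at **17**.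

**Step 10.** Hydride transfer to C6 may be slow, because C6 is the carbonyl of a vinylogous ester, and the doubly allylic C6 carbinol that forms may ionise in acetic acid. The fallback separates the two reductions. From **15**, the borohydride at −40 °C should reduce only C2 and give (1R,2S,4R,5R)-2,4-dihydroxy-10-methoxydauca-7,9-dien-6-one F11. Aqueous HCl in THF hydrolyses its vinylogous ester to (1R,2S,4R,5R)-2,4-dihydroxydauc-8-ene-6,10-dione F12, in which C6 is an ordinary saturated ketone. A second directed reduction of F12 comes back at **17**.

**Step 11.** Site selectivity between O6 and the neopentylic O2 may be insufficient, and the acyl group may isomerise from Z to E on prolonged heating. The fallback protects instead of discriminating. From **17**, the chelation-controlled reduction (conditions of step 12) gives the tetraol (1R,2S,4R,5S,6S,10R)-dauc-8-ene-2,4,6,10-tetraol F13. 2,2-Dimethoxypropane and PPTS should close an acetonide only on the syn-1,3-diol O2/O10, giving the 2,10-O-isopropylidene tetraol F14. Acylation of the one remaining secondary hydroxyl with **19** gives the 6-O-angeloyl acetonide F15, and aqueous acetic acid removes the acetonide, which comes back at **22**.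

## Further compounds

F1 | step 8 | (E)-2-methylhex-4-en-3-one | C/C=C/C(=O)C(C)C
F2 | step 8 | (4R,5S)-4,5-epoxy-2-methylhexan-3-one | C[C@@H]1O[C@H]1C(=O)C(C)C
F3 | step 8 | (1R)-1-(2,6-dimethoxy-4-methylphenyl)-2-methyl-1-[(2R,3S)-3-methyloxiran-2-yl]propan-1-ol | C[C@@H]1O[C@H]1[C@@](O)(C(C)C)c1c(OC)cc(C)cc1OC
F4 | step 8 | (2S,4R)-4-(2,6-dimethoxy-4-methylphenyl)-5-methylhexane-2,4-diol | C[C@H](O)C[C@@](O)(C(C)C)c1c(OC)cc(C)cc1OC
F5 | step 8 | (4R)-4-(2,6-dimethoxy-4-methylphenyl)-4-hydroxy-5-methylhexan-2-one | CC(=O)C[C@@](O)(C(C)C)c1c(OC)cc(C)cc1OC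
F6 | step 8 | (4R)-4-(2,6-dimethoxy-4-methylphenyl)-5-methyl-4-(trimethylsilyloxy)hexan-2-one | CC(=O)C[C@@](O[Si](C)(C)C)(C(C)C)c1c(OC)cc(C)cc1OC
F7 | step 8 | (6R)-6-(2,6-dimethoxy-4-methylphenyl)-1,1,1-trifluoro-7-methyl-6-(trimethylsilyloxy)octane-2,4-dione | O=C(CC(=O)C(F)(F)F)C[C@@](O[Si](C)(C)C)(C(C)C)c1c(OC)cc(C)cc1OC
F8 | step 8 | (4R)-1-diazo-4-(2,6-dimethoxy-4-methylphenyl)-5-methyl-4-(trimethylsilyloxy)hexan-2-one | [N-]=[N+]=CC(=O)C[C@@](O[Si](C)(C)C)(C(C)C)c1c(OC)cc(C)cc1OC
F9 | step 8 | (4R)-6,10-dimethoxy-4-(trimethylsilyloxy)-15-nordauca-5,7,9-trien-2-one (1-H analogue of 14) | COC1=CC(C)=CC(OC)=C2[C@@H]1C(=O)C[C@@]2(O[Si](C)(C)C)C(C)C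
F10 | step 9 | (1R,4R,5R)-4-hydroxydauc-8-ene-2,6,10-trione | O=C1CC(C)=CC(=O)[C@@]2(C)C(=O)C[C@@](O)(C(C)C)[C@H]12
F11 | step 10 | (1R,2S,4R,5R)-2,4-dihydroxy-10-methoxydauca-7,9-dien-6-one | O=C1C=C(C)C=C(OC)[C@@]2(C)[C@@H](O)C[C@@](O)(C(C)C)[C@H]12
F12 | step 10 | (1R,2S,4R,5R)-2,4-dihydroxydauc-8-ene-6,10-dione | O=C1CC(C)=CC(=O)[C@@]2(C)[C@@H](O)C[C@@](O)(C(C)C)[C@H]12
F13 | step 11 | (1R,2S,4R,5S,6S,10R)-dauc-8-ene-2,4,6,10-tetraol | O[C@H]1CC(C)=C[C@@H](O)[C@@]2(C)[C@@H](O)C[C@@](O)(C(C)C)[C@H]12
F14 | step 11 | 2,10-O-isopropylidene derivative of F13 | O[C@H]1CC(C)=C[C@@H](OC(C)(C)O3)[C@@]2(C)[C@@H]3C[C@@](O)(C(C)C)[C@H]12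
F15 | step 11 | 6-O-angeloyl derivative of F14 | C/C=C(/C)C(=O)O[C@H]1CC(C)=C[C@@H](OC(C)(C)O3)[C@@]2(C)[C@@H]3C[C@@](O)(C(C)C)[C@H]12
A1 | alternative 1 | 8,9-seco diene for ring-closing metathesis (cyclopentane with 1-hydroxyallyl on C1 and 1-hydroxy-3-methylbut-3-enyl on C5; tetraol shown, hydroxyls protected in practice) | C=C[C@@H](O)[C@@]1(C)[C@@H](O)C[C@@](O)(C(C)C)[C@@H]1[C@@H](O)CC(C)=C
A2 | alternative 2 | (S)-terpinen-4-ol | CC1=CC[C@](O)(C(C)C)CC1
A3 | alternative 2 | (R)-5-hydroxy-2-methyl-5-(propan-2-yl)cyclopent-1-ene-1-carbaldehyde | O=CC1=C(C)CC[C@@]1(O)C(C)C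
A4 | alternative 3 | (R)-7-allyl-3-isobutoxy-7-methylcyclohept-2-en-1-one | O=C1C=C(OCC(C)C)CCC[C@]1(C)CC=C
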